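Ring A is built last, as a benzene, around the oxygen that links it to ring B, so no aryl–oxygen coupling is needed at that ring. In one operation an inverse-electron-demand Diels–Alder reaction between a terminal aryl ethynyl ether and methyl 3-methoxy-2-oxo-2H-pyran-5-carboxylate, followed by loss of CO2, should form the C1–C2 bond of ring A (aryloxy carbon to methoxy carbon) and its C5–C6 bond, and place an ester at C4, para to the ether oxygen, where the target carries its allyl group. The precursor is the ethynyl ether of a ring B–ring C diaryl ether phenol whose ring C hydroxyl is masked as a methoxymethyl ether.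

Key step: step 11

Remark on the chemistry: the pyrone is assembled from acyclic esters, because alkoxide or carbonate bases open 3-halo-2-pyrone-5-carboxylates (with contraction to furans), so no substitution route to its methoxy group is relied on; ring A is numbered from its aryloxy carbon (C1).

Step 1
Reactants: 1 eugenol (4-allyl-2-methoxyphenol)
Product: 2 4-allyl-2-bromo-6-methoxyphenol
Conditions: NBS, i-Pr2NH (cat.), CH2Cl2, 0 °C, dark
Reagents that add atoms: N-bromosuccinimide, O=C1CCC(=O)N1Br
Why: Amine-catalysed electrophilic aromatic bromination should go ortho to the free hydroxyl (the para position is blocked by the allyl group), and the cold ionic conditions should leave the terminal alkene untouched.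

Step 2
Reactants: 3 4-bromo-2-fluoro-6-methoxybenzaldehyde
Product: 4 4-allyl-2-fluoro-6-methoxybenzaldehyde
Conditions: allyl-B(pin), PdCl2(dppf) (cat.), CsF, THF, 65 °C
Reagents that add atoms: allylboronic acid pinacol ester, C=CCB1OC(C)(C)C(C)(C)O1
Why: Suzuki–Miyaura allylation should occur readily at the bromide para to the formyl group, and mild fluoride activation should avoid both attack on the aryl fluoride and migration of the allyl double bond.

Step 3
Reactants: 2 4-allyl-2-bromo-6-methoxyphenol; 4 4-allyl-2-fluoro-6-methoxybenzaldehyde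
Product: 5 4-allyl-2-(4-allyl-2-bromo-6-methoxyphenoxy)-6-methoxybenzaldehyde
Conditions: Cs2CO3, DMF, 80 °C
Reagents that add atoms: none
Why: Nucleophilic aromatic substitution (SNAr) of the fluoride ortho to the formyl group by the phenoxide of 2 should proceed through a Meisenheimer adduct, with a carbonate base that is strong enough for the phenol but not for the benzylic allyl protons.

Step 4
Reactants: 5 4-allyl-2-(4-allyl-2-bromo-6-methoxyphenoxy)-6-methoxybenzaldehyde
Product: 7 4-allyl-2-(4-allyl-2-bromo-6-methoxyphenoxy)-6-methoxyphenol, via aryl formate 6 (not isolated)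
Conditions: H2O2 (30% aq), H2SO4 (cat.), MeOH, 20 °C
Reagents that add atoms: hydrogen peroxide, OO
Why: In this acid-catalysed Dakin (Baeyer–Villiger type) oxidation the aryl group flanked by two oxygen substituents should migrate, the formate should be methanolysed in situ, and peroxide without a peracid should not epoxidise the terminal alkenes.

Step 5
Reactants: 7 4-allyl-2-(4-allyl-2-bromo-6-methoxyphenoxy)-6-methoxyphenol
Product: 8 5-allyl-1-(4-allyl-2-bromo-6-methoxyphenoxy)-3-methoxy-2-(methoxymethoxy)benzene
Conditions: NaH, MOMCl, DMF, 0 to 20 °C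
Reagents that add atoms: chloromethyl methyl ether, COCCl
Why: Williamson-type O-alkylation of the hindered phenoxide with the reactive chloromethyl ether should give an acetal that withstands the organolithium, hydride and palladium steps that follow.

Step 6
Reactants: 8 5-allyl-1-(4-allyl-2-bromo-6-methoxyphenoxy)-3-methoxy-2-(methoxymethoxy)benzene
Product: 11 5-allyl-2-[5-allyl-3-methoxy-2-(methoxymethoxy)phenoxy]-3-methoxyphenol, via aryllithium 9 (not isolated), via lithium aryltrimethoxyborate 10 (not isolated)
Conditions: n-BuLi, THF, −78 °C; B(OMe)3, −78 to 0 °C; then H2O2, NaOH (aq), 0 to 20 °C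
Reagents that add atoms: hydrogen peroxide, OO
Why: Bromine–lithium exchange at −78 °C should outrun any deprotonation, the borate trap and alkaline peroxide oxidation (aryl shift from boron to oxygen) should put the hydroxyl exactly where bromine was, and the alkenes and the acetal are inert to alkaline peroxide.

Step 7
Reactants: 11 5-allyl-2-[5-allyl-3-methoxy-2-(methoxymethoxy)phenoxy]-3-methoxyphenol; 12 trichloroethylene
Product: 13 5-allyl-1-[(E)-1,2-dichlorovinyloxy]-2-[5-allyl-3-methoxy-2-(methoxymethoxy)phenoxy]-3-methoxybenzene
Conditions: K2CO3, DMF, 70 °C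
Reagents that add atoms: none
Why: The phenoxide should add to dichloroacetylene generated in situ from trichloroethylene, anti addition setting the E geometry of the dichlorovinyl ether (the established entry to aryl ynol ethers).

Step 8
Reactants: 13 5-allyl-1-[(E)-1,2-dichlorovinyloxy]-2-[5-allyl-3-methoxy-2-(methoxymethoxy)phenoxy]-3-methoxybenzene
Product: 16 5-allyl-1-(ethynyloxy)-2-[5-allyl-3-methoxy-2-(methoxymethoxy)phenoxy]-3-methoxybenzene, via chloroethynyl ether 14 (not isolated), via lithium acetylide 15 (not isolated)
Conditions: n-BuLi (2.3 equiv), Et2O, −78 to −40 °C; MeOH, −78 °C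
Reagents that add atoms: none
Why: Dehydrochlorination by n-BuLi, chlorine–lithium exchange and a cold methanol quench should give the terminal ynol ether (the known dichlorovinyl ether route); no proton ortho to the acetal is available for directed lithiation, and the product is to be used at once because terminal aryloxyalkynes oligomerise on storage.

Step 9
Reactants: 17 methyl (E)-3-(dimethylamino)acrylate
Product: 19 methyl 3-(dimethylamino)-2-formylacrylate, via vinamidinium chloride 18 (not isolated)
Conditions: POCl3, DMF, 0 to 70 °C; then K2CO3 (aq), 20 °C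
Reagents that add atoms: N,N-dimethylformamide, CN(C)C=O; water, O
Why: In this Vilsmeier–Haack formylation the enamino ester should attack the chloroiminium ion at its α-carbon to give a symmetrical vinamidinium salt, and mild alkaline hydrolysis of either iminium terminus gives the same formyl enaminone.

Step 10
Reactants: 19 methyl 3-(dimethylamino)-2-formylacrylate; 20 methyl methoxyacetate
Product: 22 methyl 3-methoxy-2-oxo-2H-pyran-5-carboxylate, via aldol adduct 21 (not isolated)
Conditions: LiN(i-Pr)2, THF, −78 °C; AcOH; then TsOH (cat.), AcOH, 80 °C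
Reagents that add atoms: none
Why: Aldol addition of the lithium ester enolate to the formyl group, then acid-promoted loss of water and dimethylamine and lactonisation of the resulting 5-hydroxypenta-2,4-dienoate, should give the pyrone (the condensation–lactonisation route to 2-pyranones from β-aminoacroleins and ester enolates); attack at the enamine carbon would converge on the same dienol.

Step 11
Reactants: 16 5-allyl-1-(ethynyloxy)-2-[5-allyl-3-methoxy-2-(methoxymethoxy)phenoxy]-3-methoxybenzene; 22 methyl 3-methoxy-2-oxo-2H-pyran-5-carboxylate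
Product: 24 methyl 4-{5-allyl-2-[5-allyl-3-methoxy-2-(methoxymethoxy)phenoxy]-3-methoxyphenoxy}-3-methoxybenzoate, via bridged lactone 23 (not isolated)
Conditions: 22 (1.5 equiv), BHT (cat.), toluene, 100 °C, sealed tube
Reagents that add atoms: none
Why: The electron-rich ynol ether and the electron-poor pyrone should combine in an asynchronous inverse-electron-demand [4+2] cycloaddition in which the nucleophilic terminal CH of 16 bonds to C6 of 22 (activated by both the lactone and the C5 ester) and the oxygen-bearing alkyne carbon closes onto C3, giving bridged lactone 23, which aromatises to 24 by retro-[4+2] loss of CO2. The closest known reaction type is the Diels–Alder benzannulation of 2-pyrone-5-carboxylates with ynamines, alkoxyalkynes and ketene acetals. Ring A is closed by intermolecular cycloaddition followed by cycloreversion, its C1–C2 and C5–C6 bonds being the two new sigma bonds and its other four atoms C3–C6 of the pyrone. No stereocentre remains, since the two bridgehead centres of 23 form together (racemic) and vanish on CO2 loss. The step needs regioselectivity (aryloxy carbon to C3, so that the ether ends para to the ester and ortho to the methoxy group), which the polarisation of the ynol ether and the higher electrophilicity of C6 should secure, and chemoselectivity for the alkyne over the two unactivated allyl groups, which add to such pyrones only at much higher temperature.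

Step 12
Reactants: 24 methyl 4-{5-allyl-2-[5-allyl-3-methoxy-2-(methoxymethoxy)phenoxy]-3-methoxyphenoxy}-3-methoxybenzoate
Product: 25 (4-{5-allyl-2-[5-allyl-3-methoxy-2-(methoxymethoxy)phenoxy]-3-methoxyphenoxy}-3-methoxyphenyl)methanol
Conditions: i-Bu2AlH, CH2Cl2, −78 to 0 °C
Reagents that add atoms: none
Why: Hydride reduction of the aryl ester should stop at the benzylic alcohol, and the ethers, the acetal and the isolated alkenes do not react with this hydride at low temperature.

Step 13
Reactants: 25 (4-{5-allyl-2-[5-allyl-3-methoxy-2-(methoxymethoxy)phenoxy]-3-methoxyphenoxy}-3-methoxyphenyl)methanol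
Product: 26 5-allyl-1-[4-(bromomethyl)-2-methoxyphenoxy]-2-[5-allyl-3-methoxy-2-(methoxymethoxy)phenoxy]-3-methoxybenzene
Conditions: CBr4, PPh3, CH2Cl2, 0 °C
Reagents that add atoms: tetrabromomethane, BrC(Br)(Br)Br
Why: The Appel reaction (SN2 displacement of the alkoxyphosphonium ion by bromide) is neutral and should spare the acid-labile acetal; the electron-rich benzylic bromide is to be used crude.

Step 14
Reactants: 26 5-allyl-1-[4-(bromomethyl)-2-methoxyphenoxy]-2-[5-allyl-3-methoxy-2-(methoxymethoxy)phenoxy]-3-methoxybenzene
Product: 27 5-allyl-1-(4-allyl-2-methoxyphenoxy)-2-[5-allyl-3-methoxy-2-(methoxymethoxy)phenoxy]-3-methoxybenzene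
Conditions: Bu3Sn(CH=CH2), Pd(PPh3)4 (cat.), THF, 65 °C
Reagents that add atoms: tributyl(vinyl)stannane, C=C[Sn](CCCC)(CCCC)CCCC
Why: Stille coupling of a benzylic bromide with a vinylstannane is a known route to allylarenes, and its neutral conditions should keep all three allyl groups out of conjugation.

Step 15
Reactants: 27 5-allyl-1-(4-allyl-2-methoxyphenoxy)-2-[5-allyl-3-methoxy-2-(methoxymethoxy)phenoxy]-3-methoxybenzene
Product: 28 4-allyl-2-[4-allyl-2-(4-allyl-2-methoxyphenoxy)-6-methoxyphenoxy]-6-methoxyphenol (target)
Conditions: HCl (2 M in MeOH), 20 to 40 °C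
Reagents that add atoms: none
Why: Acid-catalysed cleavage of the aryl methoxymethyl acetal through its oxocarbenium ion, trapped by methanol, should free the phenol, while aryl methyl ethers, diaryl ethers and terminal alkenes are stable to dilute methanolic HCl.

Compound list
1 | eugenol (4-allyl-2-methoxyphenol) | C=CCc1ccc(O)c(OC)c1 | starting material
2 | 4-allyl-2-bromo-6-methoxyphenol | C=CCc1cc(Br)c(O)c(OC)c1 | intermediate
3 | 4-bromo-2-fluoro-6-methoxybenzaldehyde | COc1cc(Br)cc(F)c1C=O | starting material
4 | 4-allyl-2-fluoro-6-methoxybenzaldehyde | COc1cc(CC=C)cc(F)c1C=O | intermediate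
5 | 4-allyl-2-(4-allyl-2-bromo-6-methoxyphenoxy)-6-methoxybenzaldehyde | COc1cc(CC=C)cc(Oc2c(Br)cc(CC=C)cc2OC)c1C=O | intermediate
6 | 4-allyl-2-(4-allyl-2-bromo-6-methoxyphenoxy)-6-methoxyphenyl formate (not isolated) | COc1cc(CC=C)cc(Oc2c(Br)cc(CC=C)cc2OC)c1OC=O | intermediate
7 | 4-allyl-2-(4-allyl-2-bromo-6-methoxyphenoxy)-6-methoxyphenol | COc1cc(CC=C)cc(Oc2c(Br)cc(CC=C)cc2OC)c1O | intermediate
8 | 5-allyl-1-(4-allyl-2-bromo-6-methoxyphenoxy)-3-methoxy-2-(methoxymethoxy)benzene | COCOc1c(OC)cc(CC=C)cc1Oc1c(Br)cc(CC=C)cc1OC | intermediate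
9 | aryllithium from 8, lithium in place of bromine (not isolated) | COCOc1c(OC)cc(CC=C)cc1Oc1c([Li])cc(CC=C)cc1OC | intermediate
10 | lithium trimethoxy(aryl)borate from 9 (not isolated) | [Li+].COCOc1c(OC)cc(CC=C)cc1Oc1c([B-](OC)(OC)OC)cc(CC=C)cc1OC | intermediate
11 | 5-allyl-2-[5-allyl-3-methoxy-2-(methoxymethoxy)phenoxy]-3-methoxyphenol | COCOc1c(OC)cc(CC=C)cc1Oc1c(O)cc(CC=C)cc1OC | intermediate
12 | trichloroethylene | ClC=C(Cl)Cl | starting material
13 | 5-allyl-1-[(E)-1,2-dichlorovinyloxy]-2-[5-allyl-3-methoxy-2-(methoxymethoxy)phenoxy]-3-methoxybenzene | Cl/C=C(/Cl)Oc1cc(CC=C)cc(OC)c1Oc1cc(CC=C)cc(OC)c1OCOC | intermediate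
14 | 5-allyl-1-(chloroethynyloxy)-2-[5-allyl-3-methoxy-2-(methoxymethoxy)phenoxy]-3-methoxybenzene (not isolated) | ClC#COc1cc(CC=C)cc(OC)c1Oc1cc(CC=C)cc(OC)c1OCOC | intermediate
15 | lithium acetylide of 16 (not isolated) | [Li]C#COc1cc(CC=C)cc(OC)c1Oc1cc(CC=C)cc(OC)c1OCOC | intermediate
16 | 5-allyl-1-(ethynyloxy)-2-[5-allyl-3-methoxy-2-(methoxymethoxy)phenoxy]-3-methoxybenzene | C#COc1cc(CC=C)cc(OC)c1Oc1cc(CC=C)cc(OC)c1OCOC | intermediate
17 | methyl (E)-3-(dimethylamino)acrylate | CN(C)/C=C/C(=O)OC | starting material
18 | [3-(dimethylamino)-2-(methoxycarbonyl)allylidene]dimethylammonium chloride (not isolated) | CN(C)C=C(C=[N+](C)C)C(=O)OC.[Cl-] | intermediate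
19 | methyl 3-(dimethylamino)-2-formylacrylate (push–pull double bond, geometry not fixed) | CN(C)C=C(C=O)C(=O)OC | intermediate
20 | methyl methoxyacetate | COCC(=O)OC | starting material
21 | dimethyl 4-[(dimethylamino)methylidene]-3-hydroxy-2-methoxypentanedioate (racemic diastereomer mixture, not isolated) | CN(C)C=C(C(=O)OC)C(O)C(OC)C(=O)OC | intermediate
22 | methyl 3-methoxy-2-oxo-2H-pyran-5-carboxylate | COC(=O)C1=COC(=O)C(OC)=C1 | intermediate
23 | methyl 5-(aryloxy)-4-methoxy-3-oxo-2-oxabicyclo[2.2.2]octa-5,7-diene-7-carboxylate, aryl as in 16 (racemic, not isolated) | COC(=O)C1=CC2(OC)C(=O)OC1C=C2Oc1cc(CC=C)cc(OC)c1Oc1cc(CC=C)cc(OC)c1OCOC | intermediate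
24 | methyl 4-{5-allyl-2-[5-allyl-3-methoxy-2-(methoxymethoxy)phenoxy]-3-methoxyphenoxy}-3-methoxybenzoate | COC(=O)c1ccc(Oc2cc(CC=C)cc(OC)c2Oc2cc(CC=C)cc(OC)c2OCOC)c(OC)c1 | intermediate
25 | (4-{5-allyl-2-[5-allyl-3-methoxy-2-(methoxymethoxy)phenoxy]-3-methoxyphenoxy}-3-methoxyphenyl)methanol | OCc1ccc(Oc2cc(CC=C)cc(OC)c2Oc2cc(CC=C)cc(OC)c2OCOC)c(OC)c1 | intermediate
26 | 5-allyl-1-[4-(bromomethyl)-2-methoxyphenoxy]-2-[5-allyl-3-methoxy-2-(methoxymethoxy)phenoxy]-3-methoxybenzene | BrCc1ccc(Oc2cc(CC=C)cc(OC)c2Oc2cc(CC=C)cc(OC)c2OCOC)c(OC)c1 | intermediate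
27 | 5-allyl-1-(4-allyl-2-methoxyphenoxy)-2-[5-allyl-3-methoxy-2-(methoxymethoxy)phenoxy]-3-methoxybenzene | C=CCc1ccc(Oc2cc(CC=C)cc(OC)c2Oc2cc(CC=C)cc(OC)c2OCOC)c(OC)c1 | intermediate
28 | 4-allyl-2-[4-allyl-2-(4-allyl-2-methoxyphenoxy)-6-methoxyphenoxy]-6-methoxyphenol (CNP0153774.0, achiral) | C=CCc1ccc(Oc2cc(CC=C)cc(OC)c2Oc2cc(CC=C)cc(OC)c2O)c(OC)c1 | target

Total step count: 15. Longest linear sequence: 12 steps (steps 1, 3 to 8 and 11 to 15, from eugenol).

Steps most likely to fail

Step 11. The methoxy group makes the pyrone a weaker acceptor, so the cycloaddition may be outrun by thermal oligomerisation or adventitious hydration of the terminal ynol ether. The fallback attaches ring A by nucleophilic aromatic substitution instead. It sets out from phenol 11, which with commercial 4-fluoro-3-methoxybenzaldehyde (COc1cc(C=O)ccc1F; K2CO3, DMSO, 100 °C) should give 4-{5-allyl-2-[5-allyl-3-methoxy-2-(methoxymethoxy)phenoxy]-3-methoxyphenoxy}-3-methoxybenzaldehyde F1, the fluoride para to the formyl group being displaced. Reduction with NaBH4 in MeOH at 0 °C would then give benzylic alcohol 25, where the route resumes at step 13.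

Step 10. The open-chain adduct may fail to lactonise, with retro-aldol cleavage or oligomerisation of the formyl acrylate intermediate competing with ring closure. The fallback forms the acyl–oxygen bond first. It sets out from formyl enaminone 19, which with methoxyacetyl chloride and Et3N (CH2Cl2, 0 to 20 °C) should react with the methoxyketene formed in situ in a formal [4+2] cycloaddition (acylation of the formyl oxygen, then ring closure onto the iminium carbon), giving methyl 4-(dimethylamino)-3-methoxy-2-oxo-3,4-dihydro-2H-pyran-5-carboxylate F2. Warming with TsOH (cat.) in toluene should expel dimethylamine and return the route to pyrone 22.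

Step 3. Displacement by the hindered, bromine-deactivated phenoxide may be slow enough for the carbonate base to shift the double bond of the allyl group para to the formyl group into conjugation. The fallback joins the rings before that allyl group exists. It sets out from phenol 2 and bromo aldehyde 3, which under the same SNAr conditions should give 4-bromo-2-(4-allyl-2-bromo-6-methoxyphenoxy)-6-methoxybenzaldehyde F3. A site-selective Suzuki–Miyaura allylation (allylboronic acid pinacol ester, PdCl2(dppf), CsF, THF, 50 °C) at the electron-poor, unhindered bromide para to the formyl group, rather than at the bromide on the electron-rich ring next to the ether oxygen, would return the route to aldehyde 5.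

Further compounds
F1 | step 11 | 4-{5-allyl-2-[5-allyl-3-methoxy-2-(methoxymethoxy)phenoxy]-3-methoxyphenoxy}-3-methoxybenzaldehyde | O=Cc1ccc(Oc2cc(CC=C)cc(OC)c2Oc2cc(CC=C)cc(OC)c2OCOC)c(OC)c1
F2 | step 10 | methyl 4-(dimethylamino)-3-methoxy-2-oxo-3,4-dihydro-2H-pyran-5-carboxylate (racemic diastereomer mixture) | CN(C)C1C(OC)C(=O)OC=C1C(=O)OC
F3 | step 3 | 4-bromo-2-(4-allyl-2-bromo-6-methoxyphenoxy)-6-methoxybenzaldehyde | COc1cc(Br)cc(Oc2c(Br)cc(CC=C)cc2OC)c1C=O
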